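The lower isoflavan is traced back to an isoflavone, because C2' of its pyran ring (ring C') is an isolated methylene bonded only to O1' and C3', so this one carbon can be inserted last. Heating a 2-hydroxydeoxybenzoin with a formamide acetal makes the C2'–C3' and O1'–C2' bonds and closes ring C' in a single operation. C3' stays planar for later catalyst-controlled reduction. The precursor is a benzyl aryl ketone. Its acyl arene is the future ring A' with one free ortho phenol. Its benzylic arene (central ring B') already bears the perbenzylated trans-(3R,4S)-4-arylisoflavan, assembled by auxiliary aldol, Mitsunobu etherification, cationic closure and palladium-catalysed ketone α-arylation.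

Key step: step 14

Locants: O1–C8a = upper chroman (rings A and C), and ring B is its 3-aryl group. O1'–C8a' = lower chroman (rings A' and C'). Ring B' is the central arene, bonded to C3' and to C4. The target is 3R,4S (H3/H4 trans) and 3'R. The protected series carries five benzyl ethers.

Design note: the deoxybenzoin is made directly by α-arylation of the MOM-protected lower acetophenone. This spares a homologation of the bromide and avoids adding a basic aryllithium to an enolisable arylacetamide. MOM is the only non-benzyl mask, so exactly one phenol is free in the key step.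

Assumption: compounds 1, 6, 9, 16 and 19 are taken as catalogue chemicals.

Step 1
Reactants: 1 2,3-dihydroxy-4-methoxybenzaldehyde
Product: 2 2,3-bis(benzyloxy)-4-methoxybenzaldehyde
Conditions: BnBr, K2CO3, DMF, 60 °C
Reagents that add atoms: benzyl bromide BrCc1ccccc1
Why: Williamson etherification with excess carbonate and gentle heating alkylates both phenols, the chelated one next to the aldehyde included, and gives ethers that fall in the final hydrogenolysis.

Step 2
Reactants: 2 2,3-bis(benzyloxy)-4-methoxybenzaldehyde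
Product: 3 2,3-bis(benzyloxy)-1-methoxy-4-(2-methoxyethenyl)benzene (E/Z mixture)
Conditions: MeOCH2PPh3Cl, KOt-Bu, THF, 0 °C to rt
Reagents that add atoms: (methoxymethyl)triphenylphosphonium chloride [Cl-].COC[P+](c1ccccc1)(c1ccccc1)c1ccccc1
Why: Wittig methoxymethylenation is a standard one-carbon homologation of aromatic aldehydes, and the alkene geometry is irrelevant because both isomers hydrolyse to the same aldehyde.

Step 3
Reactants: 3 enol ether (E/Z mixture)
Product: 5 [2,3-bis(benzyloxy)-4-methoxyphenyl]acetic acid, via arylacetaldehyde 4 (not isolated)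
Conditions: 2 M HCl, THF, 45 °C; then NaH2PO4, 2-methyl-2-butene, NaClO2, t-BuOH/H2O, 0 °C to rt
Reagents that add atoms: water O; sodium chlorite [Na+].[O-]Cl=O
Why: Enol ether hydrolysis followed at once by Pinnick oxidation spares the self-condensing arylacetaldehyde an isolation, and the alkene scavenger keeps hypochlorous acid away from the electron-rich ring.

Step 4
Reactants: 5 [2,3-bis(benzyloxy)-4-methoxyphenyl]acetic acid; 6 (4S)-4-benzyl-1,3-oxazolidin-2-one
Product: 8 (4S)-4-benzyl-3-{[2,3-bis(benzyloxy)-4-methoxyphenyl]acetyl}-1,3-oxazolidin-2-one, via mixed pivalic anhydride 7 (not isolated)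
Conditions: PivCl, Et3N, THF, −20 °C; then LiCl, 6, −20 °C to rt
Reagents that add atoms: none
Why: Mixed-anhydride N-acylation of an Evans oxazolidinone under LiCl/Et3N conditions needs no strong base, and attack goes to the less hindered arylacetyl carbonyl of 7.

Step 5
Reactants: 9 4-hydroxy-2-methoxybenzaldehyde
Product: 10 5-bromo-4-hydroxy-2-methoxybenzaldehyde
Conditions: NBS, MeCN, 0 °C
Reagents that add atoms: N-bromosuccinimide O=C1CCC(=O)N1Br
Why: Electrophilic aromatic bromination should go to C5, which is ortho to the free phenol and para to the methoxy group, whereas C3 is crowded between two oxygen substituents.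

Step 6
Reactants: 10 5-bromo-4-hydroxy-2-methoxybenzaldehyde
Product: 11 4-(benzyloxy)-5-bromo-2-methoxybenzaldehyde
Conditions: BnBr, K2CO3, DMF, rt
Reagents that add atoms: benzyl bromide BrCc1ccccc1
Why: Williamson etherification of an acidic para-formyl phenol is fast and removes the proton that would interfere with the boron aldol.

Step 7
Reactants: 8 arylacetyl oxazolidinone; 11 4-(benzyloxy)-5-bromo-2-methoxybenzaldehyde
Product: 14 (4S)-4-benzyl-3-{(2S,3S)-3-[4-(benzyloxy)-5-bromo-2-methoxyphenyl]-2-[2,3-bis(benzyloxy)-4-methoxyphenyl]-3-hydroxypropanoyl}-1,3-oxazolidin-2-one, via Z-dibutylboron enolate 12 (not isolated), via dibutylboron aldolate 13 (not isolated)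
Conditions: Bu2BOTf, Et3N, CH2Cl2, −78 to 0 °C; 11, −78 to 0 °C; then pH 7 buffer, MeOH, 30% H2O2, 0 °C
Reagents that add atoms: none
Why: In this Evans syn-aldol reaction soft enolisation gives the Z-boron enolate, whose Zimmerman–Traxler chair reacts on the face away from the auxiliary benzyl group, which sets the aryl-bearing carbon (future C3) as 2S and the carbinol, later sacrificed, as 3S.

Step 8
Reactants: 14 syn-aldol adduct
Product: 15 (1S,2R)-1-[4-(benzyloxy)-5-bromo-2-methoxyphenyl]-2-[2,3-bis(benzyloxy)-4-methoxyphenyl]propane-1,3-diol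
Conditions: LiBH4, H2O (1 equiv), Et2O/THF, 0 °C
Reagents that add atoms: none
Why: Reductive auxiliary removal with borohydride attacks the exocyclic imide carbonyl, releases the recoverable oxazolidinone and leaves bromide, benzyl ethers and both centres unchanged (the 2S to 2R change is only a change of priorities).

Step 9
Reactants: 15 (1S,2R)-diol; 16 3-(benzyloxy)phenol
Product: 17 (1S,2R)-1-[4-(benzyloxy)-5-bromo-2-methoxyphenyl]-3-[3-(benzyloxy)phenoxy]-2-[2,3-bis(benzyloxy)-4-methoxyphenyl]propan-1-ol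
Conditions: PPh3, DIAD, THF, 0 °C to rt
Reagents that add atoms: none
Why: In the Mitsunobu etherification the phosphonium activates the open primary hydroxyl much faster than the secondary benzylic one, which is shielded by two ortho-substituted arenes, so the phenol should enter only at the future C2 and no stereocentre is touched.

Step 10
Reactants: 17 aryl ether alcohol
Product: 18 (3R,4S)-7-(benzyloxy)-4-[4-(benzyloxy)-5-bromo-2-methoxyphenyl]-3-[2,3-bis(benzyloxy)-4-methoxyphenyl]chromane
Conditions: Bi(OTf)3 (5 mol %), CH2Cl2 (high dilution), −20 °C to rt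
Reagents that add atoms: none
Why: In this intramolecular Friedel–Crafts alkylation the alcohol ionises to a cation stabilised by the ortho-methoxy and para-benzyloxy groups, ring A attacks through the carbon para to its benzyloxy group to close the six-membered ring C, and approach anti to the C3 aryl group in a half-chair with both aryl groups pseudo-equatorial should set C4 as S (3,4-trans).

Step 11
Reactants: 19 1-[4-(benzyloxy)-2-hydroxyphenyl]ethan-1-one
Product: 20 1-[4-(benzyloxy)-2-(methoxymethoxy)phenyl]ethan-1-one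
Conditions: NaH, MOMCl, DMF, 0 °C to rt
Reagents that add atoms: chloromethyl methyl ether COCCl
Why: Full deprotonation breaks the hydrogen bond to the ketone, and O-alkylation (acetal-type phenol protection) removes the acidic proton that would disturb the enolate chemistry of step 12.

Step 12
Reactants: 18 upper-unit aryl bromide; 20 MOM-protected acetophenone
Product: 21 1-[4-(benzyloxy)-2-(methoxymethoxy)phenyl]-2-{2-(benzyloxy)-5-[(3R,4S)-7-(benzyloxy)-3-[2,3-bis(benzyloxy)-4-methoxyphenyl]chroman-4-yl]-4-methoxyphenyl}ethan-1-one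
Conditions: Pd(OAc)2 (3 mol %), XPhos (6 mol %), NaOt-Bu (2.4 equiv), toluene, 70 °C
Reagents that add atoms: none
Why: In the Buchwald–Hartwig–Miura α-arylation of an aryl methyl ketone, oxidative addition of zerovalent palladium into C–Br, enolate binding and reductive elimination form the ArCH2–C(O) link, while excess base stores the more acidic product as its enolate and the ortho-benzyloxy group adds bulk, so a second arylation is suppressed.

Step 13
Reactants: 21 MOM-protected deoxybenzoin
Product: 22 1-[4-(benzyloxy)-2-hydroxyphenyl]-2-{2-(benzyloxy)-5-[(3R,4S)-7-(benzyloxy)-3-[2,3-bis(benzyloxy)-4-methoxyphenyl]chroman-4-yl]-4-methoxyphenyl}ethan-1-one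
Conditions: p-TsOH·H2O (20 mol %), MeOH/THF, 50 °C
Reagents that add atoms: none
Why: Acid-catalysed acetal exchange (MOM cleavage) is especially easy ortho to a ketone, and benzyl ethers, the chroman and both stereocentres tolerate catalytic sulfonic acid in methanol.

Step 14
Reactants: 22 2-hydroxydeoxybenzoin bearing the upper unit
Product: 24 7-(benzyloxy)-3-{2-(benzyloxy)-5-[(3R,4S)-7-(benzyloxy)-3-[2,3-bis(benzyloxy)-4-methoxyphenyl]chroman-4-yl]-4-methoxyphenyl}-4H-chromen-4-one, via enaminone 23 (not isolated)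
Conditions: Me2NCH(OMe)2 (4 equiv), toluene, 95 °C
Reagents that add atoms: N,N-dimethylformamide dimethyl acetal COC(OC)N(C)C
Why: The acetal ionises to an amino(methoxy)carbenium ion and methoxide, the ketone is enolised at the CH2 between carbonyl and ring B', and C-aminomethylenation with loss of two methanol molecules gives enaminone 23 (C2'–C3' bond). The hydrogen-bonded ortho phenol then adds to the enaminone β-carbon and dimethylamine leaves (O1'–C2' bond), a 6-endo-trig addition–elimination that closes the pyranone ring C'. The closest known reaction type is the formamide-acetal synthesis of isoflavones from 2-hydroxydeoxybenzoins. No stereocentre is created, and C3 and C4 carry no acidifying group, so they cannot epimerise under these almost neutral conditions. The selectivity needed is chemoselectivity: there is only one enolisable position, every other phenol is a benzyl ether so the acetal finds no site for O-methylation, and the single free phenol is consumed by the cyclisation.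

Step 15
Reactants: 24 isoflavone bearing the upper unit
Product: 26 (3R,4R)-7-(benzyloxy)-3-{2-(benzyloxy)-5-[(3R,4S)-7-(benzyloxy)-3-[2,3-bis(benzyloxy)-4-methoxyphenyl]chroman-4-yl]-4-methoxyphenyl}chroman-4-ol, via isoflavanone 25 (not isolated)
Conditions: RuCl[(R,R)-TsDPEN](p-cymene) (5 mol %), HCO2H/Et3N (5:2), EtOAc, 45 °C
Reagents that add atoms: none
Why: In this Noyori–Ikariya asymmetric transfer hydrogenation run as a cascade, the ruthenium hydride first reduces C2'=C3' in conjugate fashion, isoflavanone 25 epimerises quickly at C3' through its enol in the amine-containing medium, and the (R,R)-catalyst reduces only the 3'R epimer from the face opposite the aryl group (dynamic kinetic resolution), which should set the cis-(3'R,4'R) pair regardless of the distant C3/C4 centres.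

Step 16
Reactants: 26 cis-isoflavan-4-ol
Product: 27 (3R,4S)-3-(2,3-dihydroxy-4-methoxyphenyl)-4-{4-hydroxy-5-[(3R)-7-hydroxychroman-3-yl]-2-methoxyphenyl}chroman-7-ol (CNP0112305.1)
Conditions: H2 (3 bar), Pd(OH)2/C, THF/EtOH/AcOH, rt
Reagents that add atoms: none
Why: Catalytic hydrogenolysis cleaves the five O-benzyl bonds and also the C4'–OH bond, which is benzylic and para to O7' and is therefore reduced under the same mildly acidic conditions, while C3', C3 and C4 take no part and the C4–aryl bonds are inert.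

Compound list
1 | 2,3-dihydroxy-4-methoxybenzaldehyde | COc1ccc(C=O)c(O)c1O | starting material
2 | 2,3-bis(benzyloxy)-4-methoxybenzaldehyde | COc1ccc(C=O)c(OCc2ccccc2)c1OCc1ccccc1 | intermediate
3 | 2,3-bis(benzyloxy)-1-methoxy-4-(2-methoxyethenyl)benzene (E/Z mixture) | COC=Cc1ccc(OC)c(OCc2ccccc2)c1OCc1ccccc1 | intermediate
4 | [2,3-bis(benzyloxy)-4-methoxyphenyl]acetaldehyde (not isolated) | O=CCc1ccc(OC)c(OCc2ccccc2)c1OCc1ccccc1 | intermediate
5 | [2,3-bis(benzyloxy)-4-methoxyphenyl]acetic acid | OC(=O)Cc1ccc(OC)c(OCc2ccccc2)c1OCc1ccccc1 | intermediate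
6 | (4S)-4-benzyl-1,3-oxazolidin-2-one | O=C1N[C@@H](Cc2ccccc2)CO1 | starting material
7 | [2,3-bis(benzyloxy)-4-methoxyphenyl]acetic pivalic anhydride (not isolated) | CC(C)(C)C(=O)OC(=O)Cc1ccc(OC)c(OCc2ccccc2)c1OCc1ccccc1 | intermediate
8 | (4S)-4-benzyl-3-{[2,3-bis(benzyloxy)-4-methoxyphenyl]acetyl}-1,3-oxazolidin-2-one | O=C(Cc1ccc(OC)c(OCc2ccccc2)c1OCc1ccccc1)N1[C@@H](Cc2ccccc2)COC1=O | intermediate
9 | 4-hydroxy-2-methoxybenzaldehyde | COc1cc(O)ccc1C=O | starting material
10 | 5-bromo-4-hydroxy-2-methoxybenzaldehyde | COc1cc(O)c(Br)cc1C=O | intermediate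
11 | 4-(benzyloxy)-5-bromo-2-methoxybenzaldehyde | COc1cc(OCc2ccccc2)c(Br)cc1C=O | intermediate
12 | (Z)-dibutylboron enolate of 8 (not isolated) | CCCCB(CCCC)O/C(=C\c1ccc(OC)c(OCc2ccccc2)c1OCc1ccccc1)N1[C@@H](Cc2ccccc2)COC1=O | intermediate
13 | O-dibutylboryl derivative of aldol 14 (not isolated) | O=C([C@@H](c1ccc(OC)c(OCc2ccccc2)c1OCc1ccccc1)[C@H](OB(CCCC)CCCC)c1cc(Br)c(OCc2ccccc2)cc1OC)N1[C@@H](Cc2ccccc2)COC1=O | intermediate
14 | (4S)-4-benzyl-3-{(2S,3S)-3-[4-(benzyloxy)-5-bromo-2-methoxyphenyl]-2-[2,3-bis(benzyloxy)-4-methoxyphenyl]-3-hydroxypropanoyl}-1,3-oxazolidin-2-one | O=C([C@@H](c1ccc(OC)c(OCc2ccccc2)c1OCc1ccccc1)[C@H](O)c1cc(Br)c(OCc2ccccc2)cc1OC)N1[C@@H](Cc2ccccc2)COC1=O | intermediate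
15 | (1S,2R)-1-[4-(benzyloxy)-5-bromo-2-methoxyphenyl]-2-[2,3-bis(benzyloxy)-4-methoxyphenyl]propane-1,3-diol | OC[C@@H](c1ccc(OC)c(OCc2ccccc2)c1OCc1ccccc1)[C@H](O)c1cc(Br)c(OCc2ccccc2)cc1OC | intermediate
16 | 3-(benzyloxy)phenol | Oc1cccc(OCc2ccccc2)c1 | starting material
17 | (1S,2R)-1-[4-(benzyloxy)-5-bromo-2-methoxyphenyl]-3-[3-(benzyloxy)phenoxy]-2-[2,3-bis(benzyloxy)-4-methoxyphenyl]propan-1-ol | O(C[C@@H](c1ccc(OC)c(OCc2ccccc2)c1OCc1ccccc1)[C@H](O)c1cc(Br)c(OCc2ccccc2)cc1OC)c1cccc(OCc2ccccc2)c1 | intermediate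
18 | (3R,4S)-7-(benzyloxy)-4-[4-(benzyloxy)-5-bromo-2-methoxyphenyl]-3-[2,3-bis(benzyloxy)-4-methoxyphenyl]chromane | COc1cc(OCc2ccccc2)c(Br)cc1[C@@H]1c2ccc(OCc3ccccc3)cc2OC[C@H]1c1ccc(OC)c(OCc2ccccc2)c1OCc1ccccc1 | intermediate
19 | 1-[4-(benzyloxy)-2-hydroxyphenyl]ethan-1-one | CC(=O)c1ccc(OCc2ccccc2)cc1O | starting material
20 | 1-[4-(benzyloxy)-2-(methoxymethoxy)phenyl]ethan-1-one | CC(=O)c1ccc(OCc2ccccc2)cc1OCOC | intermediate
21 | MOM-protected deoxybenzoin (name as in step 12) | O=C(Cc1cc([C@@H]4c5ccc(OCc9ccccc9)cc5OC[C@H]4c4ccc(OC)c(OCc9ccccc9)c4OCc4ccccc4)c(OC)cc1OCc1ccccc1)c1ccc(OCc9ccccc9)cc1OCOC | intermediate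
22 | 2-hydroxydeoxybenzoin, precursor of the key step (name as in step 13) | O=C(Cc1cc([C@@H]4c5ccc(OCc9ccccc9)cc5OC[C@H]4c4ccc(OC)c(OCc9ccccc9)c4OCc4ccccc4)c(OC)cc1OCc1ccccc1)c1ccc(OCc9ccccc9)cc1O | intermediate
23 | 3-(dimethylamino)prop-2-en-1-one (enaminone) derived from 22 at its CH2 (not isolated) | O=C(C(=CN(C)C)c1cc([C@@H]4c5ccc(OCc9ccccc9)cc5OC[C@H]4c4ccc(OC)c(OCc9ccccc9)c4OCc4ccccc4)c(OC)cc1OCc1ccccc1)c1ccc(OCc9ccccc9)cc1O | intermediate
24 | isoflavone, product of the key step (name as in step 14) | O=c1c(-c2cc([C@@H]4c5ccc(OCc9ccccc9)cc5OC[C@H]4c4ccc(OC)c(OCc9ccccc9)c4OCc4ccccc4)c(OC)cc2OCc2ccccc2)coc2cc(OCc9ccccc9)ccc12 | intermediate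
25 | 2',3'-dihydro derivative of 24 (isoflavanone, interconverting C3' epimers, not isolated) | O=C1C(c2cc([C@@H]4c5ccc(OCc9ccccc9)cc5OC[C@H]4c4ccc(OC)c(OCc9ccccc9)c4OCc4ccccc4)c(OC)cc2OCc2ccccc2)COc2cc(OCc9ccccc9)ccc12 | intermediate
26 | cis-(3'R,4'R)-isoflavan-4'-ol (name as in step 15) | COc1cc(OCc2ccccc2)c([C@@H]2COc3cc(OCc4ccccc4)ccc3[C@@H]2O)cc1[C@@H]1c2ccc(OCc3ccccc3)cc2OC[C@H]1c1ccc(OC)c(OCc2ccccc2)c1OCc1ccccc1 | intermediate
27 | (3R,4S)-3-(2,3-dihydroxy-4-methoxyphenyl)-4-{4-hydroxy-5-[(3R)-7-hydroxychroman-3-yl]-2-methoxyphenyl}chroman-7-ol | COc1cc(O)c([C@@H]2COc3cc(O)ccc3C2)cc1[C@@H]1c2ccc(O)cc2OC[C@H]1c1ccc(OC)c(O)c1O | target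

Total step count: 16. Longest linear sequence: 13 (steps 1–4, 7–10, 12–16).

Steps most likely to fail

Step 10.
- **What may go wrong:** the open-chain cation may be attacked from both faces. It may lose the C3 proton, which would erase the auxiliary-derived centre. The neighbouring benzyl ether oxygen of ring B may also intercept it before ring A does.
- **Fallback:** ring C is closed first and the central arene is brought in afterwards on a conformationally fixed cyclic cation. The path sets out from 8 and comes back at 18.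
- **Path:** Commercial 4-(benzyloxy)-2-hydroxybenzaldehyde is silylated (TBSCl, imidazole, DMF) to 4-(benzyloxy)-2-[(tert-butyldimethylsilyl)oxy]benzaldehyde F1. The boron aldol of 8 with this aldehyde, run as in step 7, gives the syn-aldol adduct F2, and LiBH4 reduces it to the silylated (1S,2R)-diol F3. Bu4NF in THF then frees the phenol to give the (1S,2R)-phenol diol F4. An intramolecular Mitsunobu reaction (PPh3, DIAD) joins the phenol to the primary carbon and gives (3R,4S)-7-(benzyloxy)-3-[2,3-bis(benzyloxy)-4-methoxyphenyl]chroman-4-ol F5. Commercial 2-bromo-5-methoxyphenol is benzylated (BnBr, K2CO3) to 1-(benzyloxy)-2-bromo-5-methoxybenzene F6. Used in excess under Bi(OTf)3 catalysis, this arene captures the chroman-4-yl cation from F5. Its only unhindered activated carbon is para to OBn and ortho to OMe, and it enters anti to the C3 aryl group, which gives 18.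

Step 12.
- **What may go wrong:** oxidative addition into the electron-rich ortho-alkoxy aryl bromide may be slow. Hydrodebromination or self-condensation of the ketone enolate under the basic conditions may then take over.
- **Fallback:** a non-basic zinc-enolate arylation followed by acylation of an aryllithium. The path sets out from 18 and comes back at 21.
- **Path:** Zinc dust and 4-(bromoacetyl)morpholine give the Reformatsky reagent bromo[2-(morpholin-4-yl)-2-oxoethyl]zinc F7. It couples with 18 under Pd(dba)2/Q-Phos in THF to give the arylacetic morpholine amide F8. Separately, 4-bromoresorcinol is monobenzylated at the hydroxyl remote from bromine (BnBr, K2CO3, acetone) to 5-(benzyloxy)-2-bromophenol F9. NaH/MOMCl converts this phenol into 4-(benzyloxy)-1-bromo-2-(methoxymethoxy)benzene F10. Bromine–lithium exchange (n-BuLi, THF, −78 °C) gives [4-(benzyloxy)-2-(methoxymethoxy)phenyl]lithium F11. Its addition to F8 stops at the tetrahedral adduct and releases ketone 21 on work-up.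

Step 15.
- **What may go wrong:** the cascade may stall at the conjugate-reduction stage on this bulky substrate. Epimerisation at C3' may also lag behind carbonyl reduction, which would lead to poor facial selectivity.
- **Fallback:** C3' is set by asymmetric alkene hydrogenation instead of ketone reduction. The path sets out from 24 and comes back at 27.
- **Path:** NaBH4 in THF/EtOH reduces 24 fully to the isoflavan-4'-ol isomer mixture F12. Catalytic p-TsOH in warm toluene dehydrates it to the isoflav-3'-ene F13. Hydrogenation of the trisubstituted C3'=C4' bond follows, with [Ir(cod)(L)]BArF (L = a chiral phosphinite–oxazoline, enantiomer selected for 3'R) under H2 in CH2Cl2. These conditions spare benzyl ethers and give the pentabenzyl (3'R)-isoflavan F14. Hydrogenolysis over Pd(OH)2/C gives 27.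

Further compounds
F1 | step 10 | 4-(benzyloxy)-2-[(tert-butyldimethylsilyl)oxy]benzaldehyde | O=Cc1ccc(OCc2ccccc2)cc1O[Si](C)(C)C(C)(C)C
F2 | step 10 | (4S)-4-benzyl-3-[(2S,3S)-3-{4-(benzyloxy)-2-[(tert-butyldimethylsilyl)oxy]phenyl}-2-[2,3-bis(benzyloxy)-4-methoxyphenyl]-3-hydroxypropanoyl]-1,3-oxazolidin-2-one | O=C([C@@H](c1ccc(OC)c(OCc2ccccc2)c1OCc1ccccc1)[C@H](O)c1ccc(OCc2ccccc2)cc1O[Si](C)(C)C(C)(C)C)N1[C@@H](Cc2ccccc2)COC1=O
F3 | step 10 | (1S,2R)-1-{4-(benzyloxy)-2-[(tert-butyldimethylsilyl)oxy]phenyl}-2-[2,3-bis(benzyloxy)-4-methoxyphenyl]propane-1,3-diol | OC[C@@H](c1ccc(OC)c(OCc2ccccc2)c1OCc1ccccc1)[C@H](O)c1ccc(OCc2ccccc2)cc1O[Si](C)(C)C(C)(C)C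
F4 | step 10 | (1S,2R)-1-[4-(benzyloxy)-2-hydroxyphenyl]-2-[2,3-bis(benzyloxy)-4-methoxyphenyl]propane-1,3-diol | OC[C@@H](c1ccc(OC)c(OCc2ccccc2)c1OCc1ccccc1)[C@H](O)c1ccc(OCc2ccccc2)cc1O
F5 | step 10 | (3R,4S)-7-(benzyloxy)-3-[2,3-bis(benzyloxy)-4-methoxyphenyl]chroman-4-ol | O[C@@H]1c2ccc(OCc3ccccc3)cc2OC[C@H]1c1ccc(OC)c(OCc2ccccc2)c1OCc1ccccc1
F6 | step 10 | 1-(benzyloxy)-2-bromo-5-methoxybenzene | COc1ccc(Br)c(OCc2ccccc2)c1
F7 | step 12 | bromo[2-(morpholin-4-yl)-2-oxoethyl]zinc | Br[Zn]CC(=O)N1CCOCC1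
F8 | step 12 | 2-{2-(benzyloxy)-5-[(3R,4S)-7-(benzyloxy)-3-[2,3-bis(benzyloxy)-4-methoxyphenyl]chroman-4-yl]-4-methoxyphenyl}-1-(morpholin-4-yl)ethan-1-one | O=C(Cc1cc([C@@H]4c5ccc(OCc9ccccc9)cc5OC[C@H]4c4ccc(OC)c(OCc9ccccc9)c4OCc4ccccc4)c(OC)cc1OCc1ccccc1)N1CCOCC1
F9 | step 12 | 5-(benzyloxy)-2-bromophenol | Oc1cc(OCc2ccccc2)ccc1Br
F10 | step 12 | 4-(benzyloxy)-1-bromo-2-(methoxymethoxy)benzene | COCOc1cc(OCc2ccccc2)ccc1Br
F11 | step 12 | [4-(benzyloxy)-2-(methoxymethoxy)phenyl]lithium | [Li]c1ccc(OCc2ccccc2)cc1OCOC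
F12 | step 15 | isoflavan-4'-ol from 24, mixture of C3'/C4' isomers | OC1c2ccc(OCc9ccccc9)cc2OCC1c1cc([C@@H]4c5ccc(OCc9ccccc9)cc5OC[C@H]4c4ccc(OC)c(OCc9ccccc9)c4OCc4ccccc4)c(OC)cc1OCc1ccccc1
F13 | step 15 | isoflav-3'-ene (7-benzyloxy-3-aryl-2H-chromene bearing the upper unit) | C1(c2cc([C@@H]4c5ccc(OCc9ccccc9)cc5OC[C@H]4c4ccc(OC)c(OCc9ccccc9)c4OCc4ccccc4)c(OC)cc2OCc2ccccc2)=Cc2ccc(OCc9ccccc9)cc2OC1
F14 | step 15 | pentabenzyl ether of 27, (3R,4S,3'R) | COc1cc(OCc2ccccc2)c([C@@H]2COc3cc(OCc4ccccc4)ccc3C2)cc1[C@@H]1c2ccc(OCc3ccccc3)cc2OC[C@H]1c1ccc(OC)c(OCc2ccccc2)c1OCc1ccccc1
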